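## The problem

The target is a daucane: a cyclopentane (C1–C5) trans-fused along C1–C5 to a cycloheptane (C1, C5, C6–C10). C1 carries the methyl group C15, C4 an isopropyl group and a tertiary hydroxyl, C6 the isovalerate, C8 the exocyclic methylene C14, and C9 and C10 a cis-diol. Taking the face that bears C15 as β, the substituents are 4β-OH, 5α-H, 6α-O-acyl, 9α-OH and 10α-OH. Six stereocentres (C1, C4, C5, C6, C9, C10) must therefore be set, two of them (C1, C4) fully substituted and flanking the ring-fusion methine C5. C4 can be bought; C1 and C10 must then be fixed relative to it while the seven-membered ring forms, after which C9 can be relayed from C10, C6 from C4 (1,3-anti) and C5 from the oxygen placed on C6. The awkward centre is C5: its α face is the concave one, flanked by the isopropyl group and C10, so a reagent adding hydrogen directly to a C5=C6 alkene should arrive from β and give the cis-fused epimer. Fragile points are the allylic 8(14)-en-9-ol, the single ester among four hydroxyls, the 4-hydroxy-6-ketone (an aldol) that the route passes through, and any cation at C5, which invites a semipinacol shift from the C4 carbinol. What makes a short ring construction possible is that, with C14 carried as a carboxyl carbon, the seven-membered ring is a cyclohepta-1,4-diene (C5=C6, C8=C9, C7 between them, C1–C10 opposite). This is the product pattern of a [3,3] shift of a cis-divinylcyclopropane on C6, C7, C8, and C1–C6 with C15, the isopropyl group and the C4 carbinol are the atoms of a 1-vinylcyclopentene obtainable from (S)-terpinen-4-ol.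

## Retrosynthesis

**Ester and diol unmasking (25 ⇐ 24 ⇐ 22 + 23).** The O6–acyl bond is cut last but one, because the ester would not survive the hydride steps. Acylation with 23 is clean only if C6–OH is the sole acylable hydroxyl, so the 9,10-diol is tied up as an acetonide (24, 22) and the tertiary C4–OH is left free. The forward demands are acylation of a hindered secondary alcohol and a mild acetal hydrolysis.

**C5 and C6 (22 ⇐ 21 ⇐ 20 ⇐ 19 ⇐ 18).** The C6–H and C5–H bonds and the epoxide C–O bonds are cut in turn, back to the C5=C6 alkene 18.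
- Hydroboration of 18 would be the shortest route, but should add from β and give the cis-fused epimer.
- A cationic epoxide-to-ketone shift would set 5α-H, but a C5 cation next to the C4 oxygen favours migration from C4.
- The chosen sequence therefore uses C4–OH to direct an epoxide to the β face (19) and opens it homolytically at C5, hydrogen entering anti to the oxygen on C6 (20).
- C6 is then corrected through ketone 21 by hydride delivery from the same C4–OH (22).

Alkene 18 has two stereocentres fewer than 22.

**C9 and the exocyclic alkene (18 ⇐ 17 ⇐ 16 ⇐ 15 ⇐ 14).** The acetonide is removed retrosynthetically, and the 8(14)-en-9-ol of 17 is traced through epoxy iodide 16 and epoxy alcohol 15 to the primary allylic alcohol 14. This 1,3-oxygen transposition sets C9 by the face of epoxidation, which the Ti(OiPr)4–tartrate reagent can dictate. A [2,3] selenoxide shift would leave that face to the substrate, and VO(acac)2 would have two competing directing hydroxyls. Triol 14 lacks the C9 centre and still carries both ring alkenes.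

**Adjustment of the annulation product (14 ⇐ 13 ⇐ 12).** Desilylation and ester reduction are undone, returning C14 to the ester level and both oxygens to silyl ethers. Ester 12 is the skipped diene that the key step delivers.

**Key disconnection (12 ⇐ 11 ⇐ 6 + 10).** C1–C10 is cut as a [3,3] bond and C7–C8 (with the transient C6–C8) as a carbenoid cyclopropanation. This removes the seven-membered ring and two stereocentres at once and leaves a four-step diene 6 and a two-step diazoester 10. The forward reaction must choose the vinyl group over the tetrasubstituted alkene, the carbenoid carbon over its vinylogous end, and one face of C6=C7.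

**Diene (6 ⇐ 5 ⇐ 4 ⇐ 3 ⇐ 2 ⇐ 1).** C6=C7 is cut by Wittig logic and C5=C1 by aldol condensation, and reconnecting the two carbonyls of 4 through ozonide 3 gives the cyclohexene of silyl ether 2, hence 1. The terpene supplies C1–C6, C15, the isopropyl group and the C4 stereocentre, so no asymmetric step is needed for C4.

**Diazoester (10 ⇐ 9 ⇐ 7 + 8).** C9=C10 is cut by dehydration and C8–C9 by addition of diazoacetate 7 to aldehyde 8. The other obvious route, kinetic enol silylation of a 4-oxo ester followed by diazo transfer, fixes the enol ether geometry in a step that tends to favour the cis isomer. Elimination from 9 should place the silyloxy group trans, which is what the boat transition state needs.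

## Roads not taken

**Alternative 1:** The cut is C1–C10 and C5–C6 on a preformed five-membered ring. 3-Methylcyclopent-2-en-1-one A1, the vinylalane A2 and the alkynyl aldehyde A3 would be combined under chiral copper catalysis (for example Cu(OTf)2 with a chiral carbene ligand), conjugate addition then aldol trapping giving cyclopentanone A4.
- Merits: C1 is set by a catalyst from achiral inputs, and C5 and C6 arise in the same flask with the C6 oxygen already in place. On C5/C6 this is better than the chosen plan, which spends four steps there.
- Weak points: no ring closes, so the seven-membered ring must still be made by joining C8 to C9 on a crowded cyclopentane. The C4 carbinol needs isopropyl addition to an enolisable, β-oxygenated ketone. C9 and C10 carry no oxygen (C10 bears silicon).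
- Comparison: the chosen plan sets against the C5/C6 advantage the ring closure itself, the C10 oxygen with defined configuration, and C4 from the chiral pool.

**Alternative 2:** The cut is C1–C5. Anodic oxidation of the enol ether–allylsilane A5 would give a radical cation that is attacked by the allylsilane, closing the cyclopentane to A6 with loss of silicon and capture of methanol at C6.
- Merits: the congested bond between a quaternary and a tertiary carbon forms without a metal or a diazo compound. C5–H is installed directly, which sidesteps the hardest problem of the chosen plan, and C6 arrives at the aldehyde level.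
- Weak points: A5 needs the tertiary C4 carbinol made enantioselectively in an open chain. C1 and C5 would be controlled only by the conformational preference of a carbinol whose two substituents are of similar size. The seven-membered ring, C7, C8, C14 and both diol oxygens are all still missing.
- Comparison: equal or better at C5, clearly longer after the key step; the chosen plan offers ring closure and C10 oxygenation in one operation.

**Alternative 3:** The cut is C1–C5 and C6–C7. The tethered alkyne–siloxyvinylcyclopropane A7 would undergo a (5+2) cycloaddition under [Rh(CO)2Cl]2 (monovalent rhodium) to the hydroazulene A8, closing both rings at once.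
- Merits: it is the most economical ring construction of the four. The C9 oxygen lands at the ketone level exactly where needed, so C10 hydroxylation and C8 methylenation would be direct enolate chemistry, shorter than the five-step C14-to-C9 transposition used here.
- Weak points: the reacting alkene terminus of the vinylcyclopropane is fully substituted, a class that is reluctant in this cycloaddition. C1 must be induced from C4 through the tether. A7 needs an enantioselective tertiary propargylic carbinol and a defined trisubstituted alkene. The C5=C6 alkene of A8 poses the same C5/C6 problem as 12.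
- Comparison: the chosen plan answers with C4 from a terpene, a metal-mediated step on an unhindered vinyl group with the hindered terminus left to a thermal pericyclic step, and a C1/C10 relationship fixed by the boat geometry.

Key step: step 7

Remark: (S)-(+)-terpinen-4-ol of high enantiomeric purity and methyl diazoacetate (as a solution) are taken as purchasable; names from compound 15 onward use the daucane numbering and the α/β convention defined in the first section.

## Route

Step 1
Reactants: 1 (S)-terpinen-4-ol
Product: 2 triethyl{[(1S)-4-methyl-1-(propan-2-yl)cyclohex-3-en-1-yl]oxy}silane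
Conditions: TESOTf, 2,6-lutidine, CH2Cl2, −78 → 0 °C
Reagents that add atoms: triethylsilyl trifluoromethanesulfonate, CC[Si](CC)(CC)OS(=O)(=O)C(F)(F)F
Why: Silyl triflate with a hindered pyridine base silylates tertiary alcohols (silyl ether formation); the ether prevents retro-aldol cleavage after ozonolysis and O–H insertion in step 7, and the stereocentre is not touched.

Step 2
Reactants: 2 triethyl{[(1S)-4-methyl-1-(propan-2-yl)cyclohex-3-en-1-yl]oxy}silane
Product: 4 (3S)-6-oxo-3-(propan-2-yl)-3-[(triethylsilyl)oxy]heptanal, via ozonide 3 (not isolated)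
Conditions: O3, CH2Cl2, −78 °C; then PPh3, −78 °C → rt
Reagents that add atoms: ozone, [O-][O+]=O
Why: Ozonolysis (Criegee mechanism) cleaves the only alkene; PPh3 reduces ozonide 3 to the keto aldehyde without affecting the silyl ether or the C4 centre.

Step 3
Reactants: 4 (3S)-6-oxo-3-(propan-2-yl)-3-[(triethylsilyl)oxy]heptanal
Product: 5 (5R)-2-methyl-5-(propan-2-yl)-5-[(triethylsilyl)oxy]cyclopent-1-ene-1-carbaldehyde
Conditions: piperidine (0.2 equiv), AcOH (0.2 equiv), toluene, 80 °C
Reagents that add atoms: none
Why: Intramolecular aldol condensation under amine/acid catalysis: the aldehyde enamine adds to the methyl ketone to close the five-membered ring and dehydration gives the conjugated tetrasubstituted enal. These conditions avoid the ketone-enolate pathway to the acetylcyclopentene isomer, and silyloxide is a poor leaving group for β-elimination.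

Step 4
Reactants: 5 (5R)-2-methyl-5-(propan-2-yl)-5-[(triethylsilyl)oxy]cyclopent-1-ene-1-carbaldehyde
Product: 6 (5R)-1-ethenyl-2-methyl-5-(propan-2-yl)-5-[(triethylsilyl)oxy]cyclopent-1-ene
Conditions: Ph3PCH3Br, KN(SiMe3)2, THF, 0 °C → rt
Reagents that add atoms: methyltriphenylphosphonium bromide, C[P+](c1ccccc1)(c1ccccc1)c1ccccc1.[Br-]
Why: Wittig methylenation; the small non-stabilised ylide reaches the hindered conjugated aldehyde and the enal has no acidic or eliminable position.

Step 5
Reactants: 7 methyl diazoacetate; 8 (tert-butyldimethylsilyloxy)acetaldehyde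
Product: 9 methyl 4-[(tert-butyldimethylsilyl)oxy]-2-diazo-3-hydroxybutanoate (racemic)
Conditions: DBU (0.2 equiv), MeCN, 0 °C → rt
Reagents that add atoms: none
Why: Amidine-catalysed aldol-type addition of the acidic diazoacetate C–H to an aldehyde; the new carbinol centre is racemic and is removed in step 6.

Step 6
Reactants: 9 methyl 4-[(tert-butyldimethylsilyl)oxy]-2-diazo-3-hydroxybutanoate
Product: 10 methyl (3E)-4-[(tert-butyldimethylsilyl)oxy]-2-diazobut-3-enoate
Conditions: POCl3, Et3N, CH2Cl2, 0 °C; used at once
Reagents that add atoms: none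
Why: Dehydration of a β-hydroxy α-diazo ester through its dichlorophosphate (base-mediated elimination) is an established entry to vinyldiazoacetates. Only the C4 hydrogens can be lost, and the trans enol ether, in which the silyloxy group avoids the diazoester, should predominate.

Step 7
Reactants: 6 (5R)-1-ethenyl-2-methyl-5-(propan-2-yl)-5-[(triethylsilyl)oxy]cyclopent-1-ene; 10 methyl (3E)-4-[(tert-butyldimethylsilyl)oxy]-2-diazobut-3-enoate
Product: 12 methyl (3R,8R,8aS)-8-[(tert-butyldimethylsilyl)oxy]-8a-methyl-3-(propan-2-yl)-3-[(triethylsilyl)oxy]-1,2,3,5,8,8a-hexahydroazulene-6-carboxylate, via divinylcyclopropane 11 (not isolated)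
Conditions: Rh2(S-DOSP)4 (1 mol%), hexanes, −40 °C → rt, 10 added slowly; then toluene, 90 °C
Reagents that add atoms: none
Why: Dirhodium tetrakis[(S)-N-(4-dodecylbenzenesulfonyl)prolinate], a divalent rhodium dimer, converts 10 into a donor/acceptor vinylcarbenoid that adds to the unhindered monosubstituted C6=C7 alkene of 6 in a concerted, asynchronous [2+1] step (C7–C8 and C6–C8), the siloxyvinyl arm ending cis to the cyclopentenyl group as is general for this carbenoid class. The cis-divinylcyclopropane 11 then undergoes a [3,3]-sigmatropic (Cope) shift through the boat transition state, breaking C6–C8 and forming C1–C10; this pericyclic step, driven by release of cyclopropane strain, is the closure of the seven-membered ring. The closest known reaction type is the tandem cyclopropanation/Cope rearrangement (formal [4+3] cycloaddition) of vinyldiazoacetates with 1,3-dienes, including dienes whose reacting terminus is disubstituted. In the boat the (E)-siloxy group and ring carbon C2 point outward and H10 and C15 inward, so the C10 oxygen emerges trans to C15. The absolute configuration of C1 and C10 follows from the face of C6=C7 chosen by the catalyst (the (1R,2S)-cyclopropane), because the boat then fixes which face of C5=C1 meets C10; the S-configured catalyst is assigned from the accepted facial model for this catalyst family, and its antipode reverses the sense. The step needs site selectivity (vinyl group over the tetrasubstituted alkene, carbenoid carbon over the vinylogous terminus), secured by the steric accessibility of the vinyl group and the hydrocarbon solvent, and catalyst control over the C4 centre, which is plausible because C4 is three bonds from the alkene that is cyclopropanated. Heating is included because C15 sits inside the boat and slows the rearrangement.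

Step 8
Reactants: 12 methyl (3R,8R,8aS)-8-[(tert-butyldimethylsilyl)oxy]-8a-methyl-3-(propan-2-yl)-3-[(triethylsilyl)oxy]-1,2,3,5,8,8a-hexahydroazulene-6-carboxylate
Product: 13 [(3R,8R,8aS)-8-[(tert-butyldimethylsilyl)oxy]-8a-methyl-3-(propan-2-yl)-3-[(triethylsilyl)oxy]-1,2,3,5,8,8a-hexahydroazulen-6-yl]methanol
Conditions: iBu2AlH (DIBAL-H), CH2Cl2, −78 °C; aq. KNaC4H4O6
Reagents that add atoms: none
Why: 1,2-Reduction of the conjugated ester to the primary allylic alcohol by iBu2AlH at low temperature; silyl ethers and both alkenes are inert.

Step 9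
Reactants: 13 [(3R,8R,8aS)-8-[(tert-butyldimethylsilyl)oxy]-8a-methyl-3-(propan-2-yl)-3-[(triethylsilyl)oxy]-1,2,3,5,8,8a-hexahydroazulen-6-yl]methanol
Product: 14 (3R,8R,8aS)-6-(hydroxymethyl)-8a-methyl-3-(propan-2-yl)-1,2,3,5,8,8a-hexahydroazulene-3,8-diol
Conditions: TBAF, THF, rt → 40 °C
Reagents that add atoms: none
Why: Fluoride-mediated desilylation frees the C10 and C4 hydroxyls that steer the later oxidations; it is placed after the reduction so that no γ-hydroxy enoate meets a basic reagent.

Step 10
Reactants: 14 (3R,8R,8aS)-6-(hydroxymethyl)-8a-methyl-3-(propan-2-yl)-1,2,3,5,8,8a-hexahydroazulene-3,8-diol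
Product: 15 8α,9α-epoxydauc-5-ene-4β,10α,14-triol
Conditions: Ti(OiPr)4 (1.2 equiv), L-(+)-diethyl tartrate (1.4 equiv), t-BuOOH, 4 Å MS, CH2Cl2, −20 °C
Reagents that add atoms: tert-butyl hydroperoxide, CC(C)(C)OO
Why: Sharpless asymmetric epoxidation of the primary, 2,3-disubstituted allylic alcohol: the L-(+)-tartrate complex of Ti(OiPr)4 delivers oxygen to the α face of C8=C9 (reagent control, the face on which the 10α-hydroxyl also lies), which sets C9. The C5=C6 alkene has only a tertiary allylic hydroxyl, a poor substrate for this reagent, and is left.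

Step 11
Reactants: 15 8α,9α-epoxydauc-5-ene-4β,10α,14-triol
Product: 16 8α,9α-epoxy-14-iododauc-5-ene-4β,10α-diol
Conditions: PPh3, I2, imidazole, THF, 0 °C
Reagents that add atoms: iodine, [I][I]
Why: Appel-type iodination is selective for the primary hydroxyl; the neopentyl-like secondary C10–OH and the tertiary C4–OH are too hindered, and the buffered medium leaves the epoxide intact.

Step 12
Reactants: 16 8α,9α-epoxy-14-iododauc-5-ene-4β,10α-diol
Product: 17 dauca-5,8(14)-diene-4β,9α,10α-triol
Conditions: Zn dust, EtOH, 60 °C; aq. NH4Cl
Reagents that add atoms: none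
Why: Zinc insertion into the C–I bond and β-elimination of the epoxide oxygen (reductive epoxide opening) moves the oxygen from C14 to C9 and forms the exocyclic alkene; the C9–O bond is not broken, so the configuration set in step 10 is kept.

Step 13
Reactants: 17 dauca-5,8(14)-diene-4β,9α,10α-triol
Product: 18 dauca-5,8(14)-diene-4β,9α,10α-triol 9,10-acetonide
Conditions: 2-methoxypropene, PPTS (cat.), CH2Cl2, 0 °C
Reagents that add atoms: 2-methoxypropene, COC(C)=C
Why: Acid-catalysed ketal exchange; only the cis-vicinal diol can close a dioxolane, so C4–OH remains as the one free hydroxyl.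

Step 14
Reactants: 18 dauca-5,8(14)-diene-4β,9α,10α-triol 9,10-acetonide
Product: 19 5β,6β-epoxydauc-8(14)-ene-4β,9α,10α-triol 9,10-acetonide
Conditions: VO(acac)2 (cat.), t-BuOOH, CH2Cl2, rt
Reagents that add atoms: tert-butyl hydroperoxide, CC(C)(C)OO
Why: VO(acac)2-catalysed hydroxyl-directed epoxidation: the 4β-alkoxide bound to the oxovanadium centre delivers oxygen to the β face of C5=C6, also the sterically open face. The exocyclic alkene has no free allylic hydroxyl and should react far more slowly.

Step 15
Reactants: 19 5β,6β-epoxydauc-8(14)-ene-4β,9α,10α-triol 9,10-acetonide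
Product: 20 5α-dauc-8(14)-ene-4β,6β,9α,10α-tetrol 9,10-acetonide
Conditions: Cp2TiCl2, Mn dust, cyclohexa-1,4-diene, THF, rt; aq. HCl work-up
Reagents that add atoms: none
Why: Titanocene-mediated reductive epoxide opening (Nugent–RajanBabu reaction): Cp2TiCl, a trivalent titanium species made in the flask, cleaves C5–O homolytically to the tertiary C5 radical, so no cation arises and no shift from C4 is triggered. Cyclohexadiene then transfers hydrogen to the face anti to the bulky titanoxy group on C6 and to C15 and the C4 oxygen, which sets 5α-H and the trans ring fusion.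

Step 16
Reactants: 20 5α-dauc-8(14)-ene-4β,6β,9α,10α-tetrol 9,10-acetonide
Product: 21 4β-hydroxy-9α,10α-(isopropylidenedioxy)-5α-dauc-8(14)-en-6-one
Conditions: Dess–Martin periodinane, NaHCO3, CH2Cl2, 0 °C → rt
Reagents that add atoms: none
Why: Dess–Martin oxidation of the only secondary alcohol under buffered, non-basic conditions; without base the C5 centre and the β-hydroxy ketone are not put at risk of epimerisation or retro-aldol cleavage.

Step 17
Reactants: 21 4β-hydroxy-9α,10α-(isopropylidenedioxy)-5α-dauc-8(14)-en-6-one
Product: 22 5α-dauc-8(14)-ene-4β,6α,9α,10α-tetrol 9,10-acetonide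
Conditions: Me4NBH(OAc)3, MeCN/AcOH, −20 °C
Reagents that add atoms: none
Why: Evans–Saksena reduction: the triacetoxyborohydride exchanges onto the 4β-hydroxyl and delivers hydride intramolecularly to the β face of the C6 carbonyl, giving the 1,3-anti diol, that is 6α-OH.

Step 18
Reactants: 22 5α-dauc-8(14)-ene-4β,6α,9α,10α-tetrol 9,10-acetonide; 23 isovaleryl chloride
Product: 24 5α-dauc-8(14)-ene-4β,6α,9α,10α-tetrol 9,10-acetonide 6-(3-methylbutanoate)
Conditions: pyridine, DMAP (cat.), CH2Cl2, 0 °C → rt
Reagents that add atoms: none
Why: Acylation with nucleophilic catalysis at the only secondary hydroxyl; the tertiary C4–OH does not react under these conditions.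

Step 19
Reactants: 24 5α-dauc-8(14)-ene-4β,6α,9α,10α-tetrol 9,10-acetonide 6-(3-methylbutanoate)
Product: 25 5α-dauc-8(14)-ene-4β,6α,9α,10α-tetrol 6-(3-methylbutanoate) (CNP0204264.1)
Conditions: AcOH/H2O (4:1), 40 °C
Reagents that add atoms: none
Why: Mild aqueous acid hydrolyses the dioxolane (acetal hydrolysis); the ester and the tertiary alcohol are stable, and the acidity is too low to ionise the allylic C9 carbinol.

## Compound list

1 | (S)-terpinen-4-ol, (1S)-4-methyl-1-(propan-2-yl)cyclohex-3-en-1-ol | CC1=CC[C@](O)(C(C)C)CC1 | starting material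
2 | triethyl{[(1S)-4-methyl-1-(propan-2-yl)cyclohex-3-en-1-yl]oxy}silane | CC1=CC[C@](O[Si](CC)(CC)CC)(C(C)C)CC1 | intermediate
3 | ozonide of 2 (1,2,4-trioxolane bridging the former alkene carbons; mixture at the two new centres; not isolated) | CC12CC[C@@](O[Si](CC)(CC)CC)(C(C)C)CC(OO1)O2 | intermediate
4 | (3S)-6-oxo-3-(propan-2-yl)-3-[(triethylsilyl)oxy]heptanal | O=CC[C@](O[Si](CC)(CC)CC)(C(C)C)CCC(C)=O | intermediate
5 | (5R)-2-methyl-5-(propan-2-yl)-5-[(triethylsilyl)oxy]cyclopent-1-ene-1-carbaldehyde | O=CC1=C(C)CC[C@@]1(O[Si](CC)(CC)CC)C(C)C | intermediate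
6 | (5R)-1-ethenyl-2-methyl-5-(propan-2-yl)-5-[(triethylsilyl)oxy]cyclopent-1-ene | C=CC1=C(C)CC[C@@]1(O[Si](CC)(CC)CC)C(C)C | intermediate
7 | methyl diazoacetate | COC(=O)C=[N+]=[N-] | starting material
8 | (tert-butyldimethylsilyloxy)acetaldehyde | O=CCO[Si](C)(C)C(C)(C)C | starting material
9 | methyl 4-[(tert-butyldimethylsilyl)oxy]-2-diazo-3-hydroxybutanoate (racemic) | COC(=O)C(=[N+]=[N-])C(O)CO[Si](C)(C)C(C)(C)C | intermediate
10 | methyl (3E)-4-[(tert-butyldimethylsilyl)oxy]-2-diazobut-3-enoate | COC(=O)C(=[N+]=[N-])/C=C/O[Si](C)(C)C(C)(C)C | intermediate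
11 | methyl (1R,2S)-1-[(E)-2-[(tert-butyldimethylsilyl)oxy]ethenyl]-2-[(5R)-2-methyl-5-(propan-2-yl)-5-[(triethylsilyl)oxy]cyclopent-1-en-1-yl]cyclopropane-1-carboxylate (cis-divinylcyclopropane; not isolated) | COC(=O)[C@]1(/C=C/O[Si](C)(C)C(C)(C)C)C[C@H]1C2=C(C)CC[C@@]2(O[Si](CC)(CC)CC)C(C)C | intermediate
12 | methyl (3R,8R,8aS)-8-[(tert-butyldimethylsilyl)oxy]-8a-methyl-3-(propan-2-yl)-3-[(triethylsilyl)oxy]-1,2,3,5,8,8a-hexahydroazulene-6-carboxylate (C14 ester on C8; C8=C9 and C5=C6; 10α-OTBS; 4β-OTES) | COC(=O)C1=C[C@@H](O[Si](C)(C)C(C)(C)C)[C@@]2(C)CC[C@@](O[Si](CC)(CC)CC)(C(C)C)C2=CC1 | intermediate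
13 | [(3R,8R,8aS)-8-[(tert-butyldimethylsilyl)oxy]-8a-methyl-3-(propan-2-yl)-3-[(triethylsilyl)oxy]-1,2,3,5,8,8a-hexahydroazulen-6-yl]methanol | OCC1=C[C@@H](O[Si](C)(C)C(C)(C)C)[C@@]2(C)CC[C@@](O[Si](CC)(CC)CC)(C(C)C)C2=CC1 | intermediate
14 | (3R,8R,8aS)-6-(hydroxymethyl)-8a-methyl-3-(propan-2-yl)-1,2,3,5,8,8a-hexahydroazulene-3,8-diol | OCC1=C[C@@H](O)[C@@]2(C)CC[C@@](O)(C(C)C)C2=CC1 | intermediate
15 | 8α,9α-epoxydauc-5-ene-4β,10α,14-triol | OC[C@@]12CC=C3[C@](O)(C(C)C)CC[C@]3(C)[C@H](O)[C@@H]1O2 | intermediate
16 | 8α,9α-epoxy-14-iododauc-5-ene-4β,10α-diol | IC[C@@]12CC=C3[C@](O)(C(C)C)CC[C@]3(C)[C@H](O)[C@@H]1O2 | intermediate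
17 | dauca-5,8(14)-diene-4β,9α,10α-triol | C=C1CC=C2[C@](O)(C(C)C)CC[C@]2(C)[C@H](O)[C@@H]1O | intermediate
18 | dauca-5,8(14)-diene-4β,9α,10α-triol 9,10-acetonide | C=C1CC=C2[C@](O)(C(C)C)CC[C@]2(C)[C@H](OC3(C)C)[C@@H]1O3 | intermediate
19 | 5β,6β-epoxydauc-8(14)-ene-4β,9α,10α-triol 9,10-acetonide | C=C1C[C@H]2O[C@]23[C@](O)(C(C)C)CC[C@]3(C)[C@H](OC4(C)C)[C@@H]1O4 | intermediate
20 | 5α-dauc-8(14)-ene-4β,6β,9α,10α-tetrol 9,10-acetonide | C=C1C[C@@H](O)[C@@H]2[C@](C)(CC[C@@]2(O)C(C)C)[C@H](OC3(C)C)[C@@H]1O3 | intermediate
21 | 4β-hydroxy-9α,10α-(isopropylidenedioxy)-5α-dauc-8(14)-en-6-one | C=C1CC(=O)[C@@H]2[C@](C)(CC[C@@]2(O)C(C)C)[C@H](OC3(C)C)[C@@H]1O3 | intermediate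
22 | 5α-dauc-8(14)-ene-4β,6α,9α,10α-tetrol 9,10-acetonide | C=C1C[C@H](O)[C@@H]2[C@](C)(CC[C@@]2(O)C(C)C)[C@H](OC3(C)C)[C@@H]1O3 | intermediate
23 | isovaleryl chloride (3-methylbutanoyl chloride) | CC(C)CC(Cl)=O | starting material
24 | 5α-dauc-8(14)-ene-4β,6α,9α,10α-tetrol 9,10-acetonide 6-(3-methylbutanoate) | C=C1C[C@H](OC(=O)CC(C)C)[C@@H]2[C@](C)(CC[C@@]2(O)C(C)C)[C@H](OC3(C)C)[C@@H]1O3 | intermediate
25 | 5α-dauc-8(14)-ene-4β,6α,9α,10α-tetrol 6-(3-methylbutanoate), CNP0204264.1 | C=C1C[C@H](OC(=O)CC(C)C)[C@@H]2[C@](C)(CC[C@@]2(O)C(C)C)[C@H](O)[C@@H]1O | target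

## Step count and least certain steps

Total: 19 steps. Longest linear sequence: 17 steps (steps 1–4 and 7–19, from 1); the diazoester arm (steps 5–6) is two steps and joins at step 7.

**Step 7 (key step).**
- What may go wrong: the face selection in the cyclopropanation may be poor if the catalyst and the C4 centre oppose each other, and the boat must bring C10 to the face of C1 that carries the isopropyl group, so the wanted diastereomer of 11 is the slower one to rearrange.
- Further risks: the electron-rich carbenoid may be attacked at its vinylogous, oxocarbenium-like terminus, or 10 may electrocyclise before it reaches the metal.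
- Fallback (covalent instead of catalyst control): from 6, the auxiliary-bearing diazoester (S)-pantolactonyl (3E)-4-[(tert-butyldimethylsilyl)oxy]-2-diazobut-3-enoate F1 is decomposed by achiral Rh2(O2CC7H15)4 in hexanes. This is the lactone-auxiliary version of the same tandem reaction, and the enantiomer of the auxiliary is chosen to match. The resulting pantolactonyl ester of the hydroazulene diene F2 is reduced with LiAlH4 in Et2O, which releases the auxiliary and gives 13, where the route is rejoined.

**Step 15.**
- What may go wrong: hydrogen may be delivered to the wrong face of the C5 radical, giving the cis-fused epimer, if the isopropyl group on the α face outweighs the titanoxy group, C15 and the C4 oxygen on the β face. The radical may also be captured by a second Cp2TiCl and lose the oxygen, returning alkene 18.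
- Fallback (1,2-hydride shift instead of intermolecular hydrogen transfer): from 19, the tertiary hydroxyl is silylated with 1-(trimethylsilyl)imidazole to the 4-O-trimethylsilyl epoxide F3. BF3·OEt2 in CH2Cl2 at −78 °C then effects a Meinwald rearrangement, in which hydride migrates from C6 to C5 anti to the departing oxygen, to the 4-O-trimethylsilyl ketone F4. Aqueous citric acid removes the silyl group to give 21.
- Caveat: the silyl ether remains a donor that can trigger migration from C4, which is why this sequence is the reserve and not the first choice.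

**Step 14.**
- What may go wrong: oxygen transfer to a trisubstituted alkene flanked by two fully substituted carbons may be slow, and oxidation of the exocyclic alkene may then compete.
- Fallback (epoxidise C5=C6 while no other alkene is present): from 15, VO(acac)2 and t-BuOOH give the bis-epoxide triol F5 under the same C4–OH direction. Iodination as in step 11 gives the bis-epoxy iodide F6, and zinc as in step 12 gives the 5β,6β-epoxy triol F7. Acetonide formation as in step 13 then gives 19.

**Step 10.**
- What may go wrong: the three hydroxyls of 14 may tie up the Ti(OiPr)4–tartrate complex and slow turnover, which would let the tertiary alcohol direct some oxidation to C5=C6.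
- Fallback (epoxidise before unmasking): from 13, a classical mono-ol substrate, the same tartrate reagent gives the disilyl epoxy alcohol F8, face selection then resting on the reagent alone against the C10 silyl ether. TBAF as in step 9 gives 15.

## Further compounds

F1 | step 7 | (S)-pantolactonyl (3E)-4-[(tert-butyldimethylsilyl)oxy]-2-diazobut-3-enoate | CC1(C)COC(=O)[C@H]1OC(=O)C(=[N+]=[N-])/C=C/O[Si](C)(C)C(C)(C)C
F2 | step 7 | (S)-pantolactonyl ester corresponding to 12 | CC1(C)COC(=O)[C@H]1OC(=O)C1=C[C@@H](O[Si](C)(C)C(C)(C)C)[C@@]2(C)CC[C@@](O[Si](CC)(CC)CC)(C(C)C)C2=CC1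
F3 | step 15 | 4-O-trimethylsilyl ether of 19 | C=C1C[C@H]2O[C@]23[C@](O[Si](C)(C)C)(C(C)C)CC[C@]3(C)[C@H](OC4(C)C)[C@@H]1O4
F4 | step 15 | 4-O-trimethylsilyl ether of 21 | C=C1CC(=O)[C@@H]2[C@](C)(CC[C@@]2(O[Si](C)(C)C)C(C)C)[C@H](OC3(C)C)[C@@H]1O3
F5 | step 14 | 5β,6β:8α,9α-diepoxydaucane-4β,10α,14-triol | OC[C@@]12C[C@H]3O[C@]34[C@](O)(C(C)C)CC[C@]4(C)[C@H](O)[C@@H]1O2
F6 | step 14 | 5β,6β:8α,9α-diepoxy-14-iododaucane-4β,10α-diol | IC[C@@]12C[C@H]3O[C@]34[C@](O)(C(C)C)CC[C@]4(C)[C@H](O)[C@@H]1O2
F7 | step 14 | 5β,6β-epoxydauc-8(14)-ene-4β,9α,10α-triol | C=C1C[C@H]2O[C@]23[C@](O)(C(C)C)CC[C@]3(C)[C@H](O)[C@@H]1O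
F8 | step 10 | 8α,9α-epoxide of 13 (10-O-TBS, 4-O-TES) | OC[C@@]12CC=C3[C@](O[Si](CC)(CC)CC)(C(C)C)CC[C@]3(C)[C@H](O[Si](C)(C)C(C)(C)C)[C@@H]1O2
A1 | alternative 1 | 3-methylcyclopent-2-en-1-one | CC1=CC(=O)CC1
A2 | alternative 1 | diisobutyl[1-(trimethylsilyl)ethenyl]alane | C=C([Si](C)(C)C)[Al](CC(C)C)CC(C)C
A3 | alternative 1 | 4-(trimethylsilyl)but-3-ynal | C[Si](C)(C)C#CCC=O
A4 | alternative 1 | 2-[1-hydroxy-4-(trimethylsilyl)but-3-yn-1-yl]-3-methyl-3-[1-(trimethylsilyl)ethenyl]cyclopentan-1-one (2,3-trans, anti aldol) | C[Si](C)(C)C#CC[C@H](O)[C@H]1C(=O)CC[C@]1(C)C(=C)[Si](C)(C)C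
A5 | alternative 2 | 1-methoxy-6-methyl-3-(propan-2-yl)-3-[(triethylsilyl)oxy]-8-(trimethylsilyl)octa-1,6-diene (alkene geometries open) | COC=C[C@](O[Si](CC)(CC)CC)(C(C)C)CCC(C)=CC[Si](C)(C)C
A6 | alternative 2 | 2-(dimethoxymethyl)-1-ethenyl-1-methyl-3-(propan-2-yl)-3-[(triethylsilyl)oxy]cyclopentane | C=C[C@@]1(C)CC[C@@](O[Si](CC)(CC)CC)(C(C)C)[C@@H]1C(OC)OC
A7 | alternative 3 | 1-[(tert-butyldimethylsilyl)oxy]-1-[2-methyl-5-(propan-2-yl)-5-[(triethylsilyl)oxy]hept-1-en-6-yn-1-yl]cyclopropane (alkene geometry open) | C#C[C@](O[Si](CC)(CC)CC)(C(C)C)CCC(C)=CC1(O[Si](C)(C)C(C)(C)C)CC1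
A8 | alternative 3 | hydroazulene with C9 silyl enol ether (C9=C10), C5=C6 alkene and C4 silyl ether | CC(C)[C@]1(O[Si](CC)(CC)CC)CC[C@]2(C)C=C(O[Si](C)(C)C(C)(C)C)CCC=C12
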